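**Retrosynthetic overview**
1. 14 ⇒ 13: the last step only removes six benzyl ethers and one blocking bromine.
2. 13 ⇒ 11 (key step): both pyranone rings are cut at O1–C2. This gives one open precursor carrying a 2'-hydroxychalcone and an o-hydroxyaryl β-diketone on a preformed biaryl.
3. 11 ⇒ 10 + 2 (Claisen–Schmidt). 10 ⇒ 6 + 8, so the biaryl bond is made between two simple benzenes and not between two flavonoids.
4. 6 ⇒ 4 + 5 (C-aroylation). 4 ⇒ 2 by bromine ortho and then iodine para to the one free OH, which fixes the 6-aryl pattern. 2 ⇒ 1.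
5. Ring order: benzene rings A, B (flavanone) and D, F (flavone) are bought (1 used twice, 7, 5). Ring C (flavanone pyranone, sets C2) closes first and ring E (flavone pyranone) second, in the same flask in step 7.

Assumption 1: the biaryl axis carries no stereodescriptor in the target SMILES and is treated as a rotating axis; the benzylated intermediates may show rotamers in NMR.
Assumption 2: the quinidine-derived thiourea is taken to give the 2S series. The sense is read from the CD spectrum of 13 in the first run, and the quinine-derived pseudoenantiomer replaces it if the sense is reversed.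

**Step 1**
Reactants: 1 2,4,6-trihydroxyacetophenone
Product: 2 1-[2,4-bis(benzyloxy)-6-hydroxyphenyl]ethan-1-one
Conditions: BnBr (2.1 equiv), K2CO3 (2.2 equiv), DMF, 0 °C to rt, 16 h
Reagents that add atoms: benzyl bromide, BrCc1ccccc1
Why: Williamson etherification (SN2) in which two phenoxides are alkylated, while the OH that is hydrogen-bonded to the acetyl C=O stays free at this stoichiometry.

**Step 2**
Reactants: 2 1-[2,4-bis(benzyloxy)-6-hydroxyphenyl]ethan-1-one
Product: 4 1-[4,6-bis(benzyloxy)-3-bromo-2-hydroxy-5-iodophenyl]ethan-1-one, via monobromide 3 (not isolated)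
Conditions: NBS (1.0 equiv), MeCN, 0 °C, dark, 1 h; then NIS (1.1 equiv), TFA (0.3 equiv), rt, 6 h
Reagents that add atoms: N-bromosuccinimide, O=C1CCC(=O)N1Br; N-iodosuccinimide, O=C1CCC(=O)N1I
Why: Two successive electrophilic aromatic halogenations, in which the free chelated OH sends bromine to its ortho carbon C3, so iodine can only enter at C5, para to that OH and between the two OBn groups; the bromine is a blocking group that step 8 removes.

**Step 3**
Reactants: 4 1-[4,6-bis(benzyloxy)-3-bromo-2-hydroxy-5-iodophenyl]ethan-1-one; 5 4-(benzyloxy)benzoyl chloride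
Product: 6 1-[4,6-bis(benzyloxy)-3-bromo-2-hydroxy-5-iodophenyl]-3-[4-(benzyloxy)phenyl]propane-1,3-dione
Conditions: LiN(SiMe3)2 (3.3 equiv), THF, −78 to −10 °C; 5 (1.05 equiv), −78 °C to rt; 1 M HCl
Reagents that add atoms: none
Why: Direct C-aroylation of the lithium dianion of an o-hydroxyacetophenone (one-flask equivalent of the Baker–Venkataraman sequence), in which the third equivalent of base takes up the acidic diketone proton and the amide base leaves both aryl halides untouched.

**Step 4**
Reactants: 7 3-bromo-4-hydroxybenzaldehyde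
Product: 8 4-(benzyloxy)-3-bromobenzaldehyde
Conditions: BnBr (1.1 equiv), K2CO3, DMF, rt, 4 h
Reagents that add atoms: benzyl bromide, BrCc1ccccc1
Why: Williamson etherification of the single acidic phenol, with an aldehyde that cannot enolise.

**Step 5**
Reactants: 8 4-(benzyloxy)-3-bromobenzaldehyde; 6 the iodo diketone of step 3
Product: 10 4-(benzyloxy)-3-[2,6-bis(benzyloxy)-3-bromo-4-hydroxy-5-{3-[4-(benzyloxy)phenyl]-3-oxopropanoyl}phenyl]benzaldehyde, via pinacol boronate 9 (not isolated)
Conditions: 8 (1.15 equiv), B2pin2 (1.15 equiv), Pd(dppf)Cl2 (3 mol%), KOAc, 1,4-dioxane, 90 °C, 3 h; then 6 (1.0 equiv), Pd(OAc)2 (3 mol%), SPhos (6 mol%), aq. K3PO4, 70 °C, 6 h; cold dilute HCl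
Reagents that add atoms: bis(pinacolato)diboron, CC1(C)OB(OC1(C)C)B1OC(C)(C)C(C)(C)O1 (its atoms stay only in 9)
Why: Miyaura borylation followed by Suzuki–Miyaura coupling in the same flask, in which zerovalent palladium inserts into the C–I bond of 6 much faster than into the C–Br bond next to a phenoxide, and SPhos handles the three ortho substituents of the new biaryl.

**Step 6**
Reactants: 10 the biaryl aldehyde of step 5; 2 1-[2,4-bis(benzyloxy)-6-hydroxyphenyl]ethan-1-one
Product: 11 open chalcone–diketone: ring B of 10 now carries, in place of CHO, an (E)-CH=CH–C(=O)– group bound to a 2,4-bis(benzyloxy)-6-hydroxyphenyl ring (ring A)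
Conditions: 2 (1.3 equiv), 50% aq. KOH (15 equiv), EtOH–THF 2:1, rt, 48 h; 1 M HCl to pH 4, 0 °C
Reagents that add atoms: none
Why: Claisen–Schmidt condensation in which only 2 offers a methyl ketone enolate, the diketone of 10 rests as its unreactive dianion, E1cB loss of water gives the E-enone, and strong base keeps the product open as the chalcone phenoxide.

**Step 7 (key step)**
Reactants: 11 open chalcone–diketone
Product: 13 (2S)-5,7-bis(benzyloxy)-2-{4-(benzyloxy)-3-[5,7-bis(benzyloxy)-2-[4-(benzyloxy)phenyl]-8-bromo-4-oxo-4H-chromen-6-yl]phenyl}-2,3-dihydro-4H-chromen-4-one, via flavanone diketone 12 (not isolated)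
Conditions: 1-[3,5-bis(trifluoromethyl)phenyl]-3-[(9R)-6'-methoxycinchonan-9-yl]thiourea (20 mol%), toluene (0.02 M), 0 °C, 72 h; then TsOH·H2O (0.5 equiv), 4 Å sieves, 60 °C, 3 h, same flask
Reagents that add atoms: none
Why: Proposed new method: the quinuclidine nitrogen takes the proton of the ring A 2'-OH while the thiourea binds the enone C=O, so the phenoxide adds 6-endo-trig to one face of the E-enone and sets C2 as S (the 6'-benzyloxy group twists the aroyl unit and makes closure downhill), then TsOH protonates the amine, which stops the retro-oxa-Michael path, and cyclodehydrates the o-hydroxyaryl β-diketone through its hemiketal, whose only free OH lies para to the biaryl bond so that only the 6-aryl flavone can form; the closest known reaction types are the cinchona-thiourea intramolecular oxa-Michael addition of o-hydroxyaryl alkylidene β-keto esters with a TsOH finish in the same flask, and the acid cyclodehydration that ends a Baker–Venkataraman flavone synthesis.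

**Step 8**
Reactants: 13 the hexabenzyl 8-bromo biflavonoid
Product: 14 (2S)-5,7-dihydroxy-2-{4-hydroxy-3-[5,7-dihydroxy-2-(4-hydroxyphenyl)-4-oxo-4H-chromen-6-yl]phenyl}-2,3-dihydro-4H-chromen-4-one (target)
Conditions: H2 (1 atm), 10% Pd on carbon, NaOAc (1.2 equiv), AcOH (2 equiv), THF–MeOH 1:1, rt, 8 h
Reagents that add atoms: none
Why: Catalytic hydrogenolysis cleaves the six O-benzyl bonds and the aryl C–Br bond in one pass, and the acetate buffer takes up HBr without reaching the basic pH at which 5,7-dihydroxyflavanones racemise, so C2 stays S and the flavone C=C is untouched at 1 atm.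

**Compound list**
1 | 2,4,6-trihydroxyacetophenone | CC(=O)c1c(O)cc(O)cc1O | starting material
2 | 1-[2,4-bis(benzyloxy)-6-hydroxyphenyl]ethan-1-one | CC(=O)c1c(O)cc(OCc2ccccc2)cc1OCc1ccccc1 | intermediate
3 | 1-[4,6-bis(benzyloxy)-3-bromo-2-hydroxyphenyl]ethan-1-one (not isolated) | CC(=O)c1c(O)c(Br)c(OCc2ccccc2)cc1OCc1ccccc1 | intermediate
4 | 1-[4,6-bis(benzyloxy)-3-bromo-2-hydroxy-5-iodophenyl]ethan-1-one | CC(=O)c1c(O)c(Br)c(OCc2ccccc2)c(I)c1OCc1ccccc1 | intermediate
5 | 4-(benzyloxy)benzoyl chloride | O=C(Cl)c1ccc(OCc2ccccc2)cc1 | starting material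
6 | 1-[4,6-bis(benzyloxy)-3-bromo-2-hydroxy-5-iodophenyl]-3-[4-(benzyloxy)phenyl]propane-1,3-dione (drawn as diketo tautomer) | O=C(CC(=O)c1ccc(OCc2ccccc2)cc1)c1c(O)c(Br)c(OCc2ccccc2)c(I)c1OCc1ccccc1 | intermediate
7 | 3-bromo-4-hydroxybenzaldehyde | O=Cc1ccc(O)c(Br)c1 | starting material
8 | 4-(benzyloxy)-3-bromobenzaldehyde | O=Cc1ccc(OCc2ccccc2)c(Br)c1 | intermediate
9 | 4-(benzyloxy)-3-(4,4,5,5-tetramethyl-1,3,2-dioxaborolan-2-yl)benzaldehyde (not isolated) | O=Cc1ccc(OCc2ccccc2)c(B2OC(C)(C)C(C)(C)O2)c1 | intermediate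
10 | biaryl aldehyde–diketone (name as in step 5) | O=Cc1ccc(OCc2ccccc2)c(c1)-c1c(OCc2ccccc2)c(Br)c(O)c(C(=O)CC(=O)c2ccc(OCc3ccccc3)cc2)c1OCc1ccccc1 | intermediate
11 | open (E)-chalcone–diketone | O=C(/C=C/c1ccc(OCc2ccccc2)c(c1)-c1c(OCc2ccccc2)c(Br)c(O)c(C(=O)CC(=O)c2ccc(OCc3ccccc3)cc2)c1OCc1ccccc1)c1c(O)cc(OCc2ccccc2)cc1OCc1ccccc1 | intermediate
12 | (2S)-flavanone with ring E still open as the β-diketone (not isolated) | O=C1C[C@@H](c2ccc(OCc3ccccc3)c(-c3c(OCc4ccccc4)c(Br)c(O)c(C(=O)CC(=O)c4ccc(OCc5ccccc5)cc4)c3OCc3ccccc3)c2)Oc2cc(OCc3ccccc3)cc(OCc3ccccc3)c21 | intermediate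
13 | (2S)-hexa-O-benzyl-8-bromo flavanone–flavone (name as in step 7) | O=C1C[C@@H](c2ccc(OCc3ccccc3)c(-c3c(OCc4ccccc4)c(Br)c4oc(-c5ccc(OCc6ccccc6)cc5)cc(=O)c4c3OCc3ccccc3)c2)Oc2cc(OCc3ccccc3)cc(OCc3ccccc3)c21 | intermediate
14 | (2S)-2,3-dihydrorobustaflavone, CNP0277421.1 | O=C1C[C@@H](c2ccc(O)c(-c3c(O)cc4oc(-c5ccc(O)cc5)cc(=O)c4c3O)c2)Oc2cc(O)cc(O)c21 | target

**Total steps:** 8. **Longest linear sequence:** 7 (steps 1, 2, 3, 5, 6, 7, 8).

**Three steps most likely to fail**

Step 7. An unactivated chalcone may close slowly or with modest ee, and the acidic diketone may tie up the catalyst. Recrystallising 13 can raise a moderate ee but cannot rescue a low one.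

The fallback sets out from 2 and 10 and comes back at 13. Compound 2 is C-carboxylated (LiN(SiMe3)2, di-tert-butyl dicarbonate, THF, −78 °C) to tert-butyl 3-[2,4-bis(benzyloxy)-6-hydroxyphenyl]-3-oxopropanoate F1. Knoevenagel condensation with 10 (piperidine, AcOH, 4 Å sieves, toluene, rt) gives the alkylidene β-keto ester F2. This doubly activated acceptor closes at −25 °C under the same thiourea to the 3-(tert-butoxycarbonyl)flavanone F3. TsOH at 80 °C in the same flask then cleaves the ester, decarboxylates and closes ring E to give 13.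

Step 5. The iodide is flanked by two benzyloxy groups. The free phenol and diketone can bind palladium, or ring E can close early under the phosphate base.

The fallback sets out from 4 (with 5 and 9) and comes back at 10. Compound 4 is O-aroylated with 5 (K2CO3, acetone, rt) to 2-acetyl-3,5-bis(benzyloxy)-6-bromo-4-iodophenyl 4-(benzyloxy)benzoate F4, which has neither a free phenol nor a chelating diketone. Suzuki coupling with 9 (Pd(OAc)2, SPhos, anhydrous K3PO4, toluene, 80 °C) gives the biaryl ester aldehyde F5. LiN(SiMe3)2 at −78 °C in dilute THF then triggers the Baker–Venkataraman O-to-C aroyl shift to 10.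

Step 6. The diketone enolate may add to the aldehyde or to the new enone, or it may suffer retro-Claisen cleavage during the long exposure to hydroxide.

The fallback sets out from 2 and 8 and comes back at 11. Claisen–Schmidt condensation of 2 with 8 (KOH, EtOH, rt), with no diketone present, gives the bromochalcone F6. Miyaura borylation (B2pin2, Pd(dppf)Cl2, KOAc, dioxane, 80 °C) gives the chalcone boronate F7. Suzuki coupling with 6 under the second-stage conditions of step 5 gives 11. A short KOH/EtOH treatment and cold acidification reopens any flavanone that the phosphate base has closed.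

**Further compounds**
F1 | step 7 | tert-butyl 3-[2,4-bis(benzyloxy)-6-hydroxyphenyl]-3-oxopropanoate | CC(C)(C)OC(=O)CC(=O)c1c(O)cc(OCc2ccccc2)cc1OCc1ccccc1
F2 | step 7 | alkylidene β-keto ester from F1 and 10 (E/Z mixture, geometry not defined) | CC(C)(C)OC(=O)C(=Cc1ccc(OCc2ccccc2)c(c1)-c1c(OCc2ccccc2)c(Br)c(O)c(C(=O)CC(=O)c2ccc(OCc3ccccc3)cc2)c1OCc1ccccc1)C(=O)c1c(O)cc(OCc2ccccc2)cc1OCc1ccccc1
F3 | step 7 | (2S)-3-(tert-butoxycarbonyl)flavanone with ring E open (C3 labile, not defined) | O=C1C(C(=O)OC(C)(C)C)[C@@H](c2ccc(OCc3ccccc3)c(-c3c(OCc4ccccc4)c(Br)c(O)c(C(=O)CC(=O)c4ccc(OCc5ccccc5)cc4)c3OCc3ccccc3)c2)Oc2cc(OCc3ccccc3)cc(OCc3ccccc3)c21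
F4 | step 5 | 2-acetyl-3,5-bis(benzyloxy)-6-bromo-4-iodophenyl 4-(benzyloxy)benzoate | CC(=O)c1c(OC(=O)c2ccc(OCc3ccccc3)cc2)c(Br)c(OCc2ccccc2)c(I)c1OCc1ccccc1
F5 | step 5 | biaryl ester aldehyde (F4 with iodine replaced by 2-(benzyloxy)-5-formylphenyl) | CC(=O)c1c(OC(=O)c2ccc(OCc3ccccc3)cc2)c(Br)c(OCc2ccccc2)c(-c2cc(C=O)ccc2OCc2ccccc2)c1OCc1ccccc1
F6 | step 6 | (E)-1-[2,4-bis(benzyloxy)-6-hydroxyphenyl]-3-[4-(benzyloxy)-3-bromophenyl]prop-2-en-1-one | O=C(/C=C/c1ccc(OCc2ccccc2)c(Br)c1)c1c(O)cc(OCc2ccccc2)cc1OCc1ccccc1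
F7 | step 6 | pinacol boronate of F6 | O=C(/C=C/c1ccc(OCc2ccccc2)c(B2OC(C)(C)C(C)(C)O2)c1)c1c(O)cc(OCc2ccccc2)cc1OCc1ccccc1
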